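**Retrosynthetic overview**

1. Drimane numbering is used for the bicycle (ring A = C1–C5 and C10, ring B = C5–C10, C11 = benzylic CH2, C12 = methyl on C8). The last C–C bond is C11–aryl, made by Negishi coupling of drimenyl iodide with the MOM-protected 5-bromobenzoate, followed by MOM removal.
2. The iodide comes from (−)-drimenol, which comes from a bicyclic N-acyloxazolidinone by a rhodium-hydride shift of the alkene from C6=C7 to C7=C8 and reductive removal of the auxiliary.
3. Key disconnection: both carbocycles are formed in one auxiliary-controlled intramolecular Diels–Alder reaction of an acyclic (2E,8E,10E)-trienoyl oxazolidinone. The new bonds are C5–C10 (the ring-fusion bond, which closes ring A and ring B at once) and C8–C9.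
4. Enabling feature: ring B is a cyclohexene whose C9 carries an exocyclic carbon (C11) that can be a carbonyl, so C9=C10 serves as dienophile and C5=C6–C7=C8 as diene. Ring A has no functional group, so C1–C4 (with the C4 gem-dimethyl) is simply the tether between C10 and C5; the C6=C7 alkene that results is one position from C7=C8.
5. The triene is assembled from 2,2-dimethylpent-4-enal (C1–C5 and the C4 methyls), a crotylphosphonate (C6–C8, C12) and ethyl acetoacetate (C9–C11 and the C10 methyl). Rings A and B form together in step 7; the arene is bought.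

Key step: step 7

Remark: crotyl bromide 1 is taken as the E isomer (commercial material is predominantly E); the C8 configuration set by the diene geometry is erased in step 8.

**Route**

Step 1
Reactants: 1 (E)-1-bromobut-2-ene; 2 triethyl phosphite
Product: 3 diethyl [(2E)-but-2-en-1-yl]phosphonate
Conditions: neat, 130 °C, bromoethane distilled off
Reagents that add atoms: none
Why: Michaelis–Arbuzov reaction of a primary allylic bromide, which should proceed by SN2 attack of phosphorus at C1 and keep the E alkene.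

Step 2
Reactants: 3 diethyl [(2E)-but-2-en-1-yl]phosphonate; 4 2,2-dimethylpent-4-enal
Product: 5 (5E,7E)-4,4-dimethylnona-1,5,7-triene
Conditions: n-BuLi, THF/DMPU, −78 °C; then 4, −78 °C → rt
Reagents that add atoms: none
Why: Horner–Wadsworth–Emmons olefination of a non-enolizable α-quaternary aldehyde with a lithiated allylic phosphonate, which should react at its α-carbon and give the new alkene E for steric reasons (no stereocentre is formed).

Step 3
Reactants: 6 ethyl acetoacetate
Product: 7 ethyl (2E)-3-{[(trifluoromethyl)sulfonyl]oxy}but-2-enoate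
Conditions: Me4NOH (aq.), hexanes, 5 °C; then Tf2O
Reagents that add atoms: trifluoromethanesulfonic anhydride, O=S(=O)(OS(=O)(=O)C(F)(F)F)C(F)(F)F
Why: O-sulfonylation of the non-chelated tetramethylammonium enolate of a β-keto ester, which should place the triflate trans to the ester because no metal chelate holds the enolate in the Z form.

Step 4
Reactants: 5 (5E,7E)-4,4-dimethylnona-1,5,7-triene; 7 ethyl (2E)-3-{[(trifluoromethyl)sulfonyl]oxy}but-2-enoate
Product: 9 ethyl (2E,8E,10E)-3,7,7-trimethyldodeca-2,8,10-trienoate, via B-alkyl-9-BBN adduct 8 (not isolated)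
Conditions: 9-BBN, THF, 0 °C → rt; then 7, PdCl2(dppf) (3 mol %), K3PO4 (3 M aq.), DMF, 50 °C
Reagents that add atoms: none
Why: chemoselective hydroboration of the monosubstituted terminal alkene followed by B-alkyl Suzuki–Miyaura coupling with the enol triflate, which should proceed with retention at the sp2 carbon and so deliver the (2E) trisubstituted enoate (no stereocentre is formed).

Step 5
Reactants: 9 ethyl (2E,8E,10E)-3,7,7-trimethyldodeca-2,8,10-trienoate
Product: 10 (2E,8E,10E)-3,7,7-trimethyldodeca-2,8,10-trienoic acid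
Conditions: LiOH, THF/MeOH/H2O, 40 °C; then 1 M HCl
Reagents that add atoms: lithium hydroxide, [Li+].[OH-]
Why: ester saponification, which should leave the three E double bonds untouched under mild hydroxide conditions.

Step 6
Reactants: 10 (2E,8E,10E)-3,7,7-trimethyldodeca-2,8,10-trienoic acid; 11 (4S)-4-benzyl-1,3-oxazolidin-2-one
Product: 13 (4S)-4-benzyl-3-[(2E,8E,10E)-3,7,7-trimethyldodeca-2,8,10-trienoyl]-1,3-oxazolidin-2-one, via mixed pivalic anhydride 12 (not isolated)
Conditions: PivCl, Et3N, THF, −20 °C; then LiCl, 11, −20 °C → rt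
Reagents that add atoms: none
Why: N-acylation of the oxazolidinone through a mixed anhydride, in which the nitrogen should attack the less hindered enoyl carbonyl and the auxiliary stereocentre is carried in unchanged.

Step 7
Reactants: 13 (4S)-4-benzyl-3-[(2E,8E,10E)-3,7,7-trimethyldodeca-2,8,10-trienoyl]-1,3-oxazolidin-2-one
Product: 14 (4S)-4-benzyl-3-{[(1S,2S,4aS,8aS)-2,5,5,8a-tetramethyl-1,2,4a,5,6,7,8,8a-octahydronaphthalen-1-yl]carbonyl}-1,3-oxazolidin-2-one
Conditions: Me2AlCl (1.4 equiv), CH2Cl2, −30 → 0 °C; 1 M HCl quench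
Reagents that add atoms: none
Why: Me2AlCl in excess should turn the imide into a cationic, two-point chelated s-cis dienophile, and the tethered (E,E)-diene then adds across C9=C10 in a concerted but asynchronous intramolecular Diels–Alder reaction in which the C5–C10 bond (β-carbon of the dienophile to the diene terminus next to C4) leads. The closest known reaction type is the dialkylaluminium-chloride-promoted intramolecular Diels–Alder reaction of (E,E,E)-trienoyl oxazolidinones to trans-fused bicyclo[4.4.0]decenes, and the extra β-methyl group should only lower the rate. Ring A (C10, C1–C5) is closed by the C5–C10 bond alone as the six-membered tether ring of the cycloaddition, and ring B (C5–C10) is closed suprafacially by C5–C10 together with C8–C9, leaving C6=C7. C9 and C10 are set cis (C11 and the C10 methyl on one face) by the E geometry of the dienophile, C5–H is set trans to the C10 methyl by the endo transition state (carbonyl under the diene), C8 follows from the E diene terminus and is erased in step 8, and the absolute sense comes from the (S)-benzyl group, which blocks one face of the chelated enoyl unit so that the diene adds from the opposite face. The step needs endo over exo and one π-face over the other, both of which the aluminium chelate enforces, while the C4 gem-dimethyl group in the tether favours the folded conformer in which C5 reaches C10.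

Step 8
Reactants: 14 (4S)-4-benzyl-3-{[(1S,2S,4aS,8aS)-2,5,5,8a-tetramethyl-1,2,4a,5,6,7,8,8a-octahydronaphthalen-1-yl]carbonyl}-1,3-oxazolidin-2-one
Product: 15 (4S)-4-benzyl-3-{[(1S,4aS,8aS)-2,5,5,8a-tetramethyl-1,4,4a,5,6,7,8,8a-octahydronaphthalen-1-yl]carbonyl}-1,3-oxazolidin-2-one
Conditions: RhCl3·3H2O (10 mol %), EtOH, 75 °C
Reagents that add atoms: none
Why: rhodium-hydride-catalysed positional alkene isomerization (addition then β-hydride elimination), in which Rh–H should add to the open α face of C6=C7, remove the cis H-8α and stop at the trisubstituted C7=C8 alkene because further migration would need a tertiary alkyl–rhodium species, while the C8 stereocentre and the 1,3-diaxial C8-methyl/C10-methyl strain disappear.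

Step 9
Reactants: 15 (4S)-4-benzyl-3-{[(1S,4aS,8aS)-2,5,5,8a-tetramethyl-1,4,4a,5,6,7,8,8a-octahydronaphthalen-1-yl]carbonyl}-1,3-oxazolidin-2-one
Product: 16 (−)-drimenol [(1S,4aS,8aS)-2,5,5,8a-tetramethyl-1,4,4a,5,6,7,8,8a-octahydronaphthalen-1-yl]methanol
Conditions: LiBH4, MeOH (1 equiv), Et2O, 0 °C → rt
Reagents that add atoms: none
Why: reductive cleavage of an N-acyloxazolidinone, in which hydride should attack the exocyclic carbonyl and release the primary alcohol without touching C9, the auxiliary being recovered.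

Step 10
Reactants: 16 (−)-drimenol
Product: 17 (1S,4aS,8aS)-1-(iodomethyl)-2,5,5,8a-tetramethyl-1,4,4a,5,6,7,8,8a-octahydronaphthalene (drimenyl iodide)
Conditions: I2, PPh3, imidazole, CH2Cl2, 0 °C → rt
Reagents that add atoms: iodine, II
Why: Appel-type iodination of a primary alcohol, an SN2 displacement at C11 that should not disturb the neighbouring C9 stereocentre or the homoallylic alkene.

Step 11
Reactants: 18 methyl 2,3,4-trihydroxybenzoate
Product: 19 methyl 5-bromo-2,3,4-trihydroxybenzoate
Conditions: NBS, MeCN, −10 °C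
Reagents that add atoms: N-bromosuccinimide, O=C1CCC(=O)N1Br
Why: electrophilic aromatic bromination, which should occur only at C5, the one free position that is ortho to the 4-OH, para to the 2-OH and meta to the ester.

Step 12
Reactants: 19 methyl 5-bromo-2,3,4-trihydroxybenzoate
Product: 20 methyl 5-bromo-2,3,4-tris(methoxymethoxy)benzoate
Conditions: NaH, MOMCl, DMF, 0 °C → rt
Reagents that add atoms: chloromethyl methyl ether, COCCl
Why: Williamson-type O-alkylation of the three phenoxides, which should give a tris-MOM ether that tolerates the organozinc coupling.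

Step 13
Reactants: 17 drimenyl iodide; 20 methyl 5-bromo-2,3,4-tris(methoxymethoxy)benzoate
Product: 22 methyl 2,3,4-tris(methoxymethoxy)-5-{[(1S,4aS,8aS)-2,5,5,8a-tetramethyl-1,4,4a,5,6,7,8,8a-octahydronaphthalen-1-yl]methyl}benzoate, via drimenylzinc iodide 21 (not isolated)
Conditions: Zn dust, LiCl, THF, 40 °C; then 20, Pd(OAc)2 (3 mol %), SPhos (6 mol %), THF, 50 °C
Reagents that add atoms: none
Why: direct zinc insertion into the primary iodide followed by Negishi sp3–sp2 cross-coupling, which tolerates the methyl ester and should form the C11–aryl bond without touching C9 because the metal sits one carbon away from the stereocentre.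

Step 14
Reactants: 22 methyl 2,3,4-tris(methoxymethoxy)-5-{[(1S,4aS,8aS)-2,5,5,8a-tetramethyl-1,4,4a,5,6,7,8,8a-octahydronaphthalen-1-yl]methyl}benzoate
Product: 23 methyl 2,3,4-trihydroxy-5-{[(1S,4aS,8aS)-2,5,5,8a-tetramethyl-1,4,4a,5,6,7,8,8a-octahydronaphthalen-1-yl]methyl}benzoate (CNP0185238.1)
Conditions: HCl (0.5 M in MeOH), 0 °C → rt
Reagents that add atoms: none
Why: acid-catalysed acetal exchange (MOM ether methanolysis), which should free the three phenols while the methyl ester is degenerate to methanolysis and the trisubstituted alkene is left alone at low temperature.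

**Compound list**

1 | (E)-1-bromobut-2-ene (crotyl bromide) | C/C=C/CBr | starting material
2 | triethyl phosphite | CCOP(OCC)OCC | starting material
3 | diethyl [(2E)-but-2-en-1-yl]phosphonate | C/C=C/CP(=O)(OCC)OCC | intermediate
4 | 2,2-dimethylpent-4-enal | C=CCC(C)(C)C=O | starting material
5 | (5E,7E)-4,4-dimethylnona-1,5,7-triene | C=CCC(C)(C)/C=C/C=C/C | intermediate
6 | ethyl acetoacetate | CCOC(=O)CC(C)=O | starting material
7 | ethyl (2E)-3-{[(trifluoromethyl)sulfonyl]oxy}but-2-enoate | CCOC(=O)/C=C(\C)OS(=O)(=O)C(F)(F)F | intermediate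
8 | 9-[(5E,7E)-4,4-dimethylnona-5,7-dien-1-yl]-9-borabicyclo[3.3.1]nonane (B-alkyl-9-BBN adduct) | C/C=C/C=C/C(C)(C)CCCB1C2CCCC1CCC2 | intermediate
9 | ethyl (2E,8E,10E)-3,7,7-trimethyldodeca-2,8,10-trienoate | CCOC(=O)/C=C(\C)CCCC(C)(C)/C=C/C=C/C | intermediate
10 | (2E,8E,10E)-3,7,7-trimethyldodeca-2,8,10-trienoic acid | OC(=O)/C=C(\C)CCCC(C)(C)/C=C/C=C/C | intermediate
11 | (4S)-4-benzyl-1,3-oxazolidin-2-one | O=C1N[C@@H](Cc2ccccc2)CO1 | starting material
12 | 2,2-dimethylpropanoic (2E,8E,10E)-3,7,7-trimethyldodeca-2,8,10-trienoic anhydride (mixed pivalic anhydride) | CC(C)(C)C(=O)OC(=O)/C=C(\C)CCCC(C)(C)/C=C/C=C/C | intermediate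
13 | (4S)-4-benzyl-3-[(2E,8E,10E)-3,7,7-trimethyldodeca-2,8,10-trienoyl]-1,3-oxazolidin-2-one | C/C=C/C=C/C(C)(C)CCC/C(C)=C/C(=O)N1C(=O)OC[C@@H]1Cc1ccccc1 | intermediate
14 | (4S)-4-benzyl-3-{[(1S,2S,4aS,8aS)-2,5,5,8a-tetramethyl-1,2,4a,5,6,7,8,8a-octahydronaphthalen-1-yl]carbonyl}-1,3-oxazolidin-2-one (drim-6-ene skeleton, 8β-methyl) | O=C([C@H]1[C@@H](C)C=C[C@H]2C(C)(C)CCC[C@]12C)N1C(=O)OC[C@@H]1Cc1ccccc1 | intermediate
15 | (4S)-4-benzyl-3-{[(1S,4aS,8aS)-2,5,5,8a-tetramethyl-1,4,4a,5,6,7,8,8a-octahydronaphthalen-1-yl]carbonyl}-1,3-oxazolidin-2-one (drim-7-ene skeleton) | O=C([C@H]1C(C)=CC[C@H]2C(C)(C)CCC[C@]12C)N1C(=O)OC[C@@H]1Cc1ccccc1 | intermediate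
16 | (−)-drimenol, [(1S,4aS,8aS)-2,5,5,8a-tetramethyl-1,4,4a,5,6,7,8,8a-octahydronaphthalen-1-yl]methanol | OC[C@H]1C(C)=CC[C@H]2C(C)(C)CCC[C@]12C | intermediate
17 | (1S,4aS,8aS)-1-(iodomethyl)-2,5,5,8a-tetramethyl-1,4,4a,5,6,7,8,8a-octahydronaphthalene (drimenyl iodide) | IC[C@H]1C(C)=CC[C@H]2C(C)(C)CCC[C@]12C | intermediate
18 | methyl 2,3,4-trihydroxybenzoate | COC(=O)c1ccc(O)c(O)c1O | starting material
19 | methyl 5-bromo-2,3,4-trihydroxybenzoate | COC(=O)c1cc(Br)c(O)c(O)c1O | intermediate
20 | methyl 5-bromo-2,3,4-tris(methoxymethoxy)benzoate | COC(=O)c1cc(Br)c(OCOC)c(OCOC)c1OCOC | intermediate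
21 | iodo{[(1S,4aS,8aS)-2,5,5,8a-tetramethyl-1,4,4a,5,6,7,8,8a-octahydronaphthalen-1-yl]methyl}zinc (drimenylzinc iodide) | I[Zn]C[C@H]1C(C)=CC[C@H]2C(C)(C)CCC[C@]12C | intermediate
22 | methyl 2,3,4-tris(methoxymethoxy)-5-{[(1S,4aS,8aS)-2,5,5,8a-tetramethyl-1,4,4a,5,6,7,8,8a-octahydronaphthalen-1-yl]methyl}benzoate | COC(=O)c1cc(C[C@H]2C(C)=CC[C@H]3C(C)(C)CCC[C@]23C)c(OCOC)c(OCOC)c1OCOC | intermediate
23 | methyl 2,3,4-trihydroxy-5-{[(1S,4aS,8aS)-2,5,5,8a-tetramethyl-1,4,4a,5,6,7,8,8a-octahydronaphthalen-1-yl]methyl}benzoate | COC(=O)c1cc(C[C@H]2C(C)=CC[C@H]3C(C)(C)CCC[C@]23C)c(O)c(O)c1O | target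

**Step count**

Total: 14 steps. Longest linear sequence: 11 steps (1, 2, 4, 5, 6, 7, 8, 9, 10, 13, 14).

**Steps most likely to fail**

Step 7 (key cycloaddition). The β,β-disubstituted dienophile is deactivated, so ring closure may be too slow under aluminium chelation and diene decomposition or leakage through an exo, cis-fused pathway may compete. The fallback sets out from 9 and comes back at 16; it moves the dienophile to the aldehyde oxidation level and changes the source of asymmetry from auxiliary to catalyst. Reduction of 9 with i-Bu2AlH (CH2Cl2, −78 °C) should give (2E,8E,10E)-3,7,7-trimethyldodeca-2,8,10-trien-1-ol F1. Oxidation with MnO2 should give (2E,8E,10E)-3,7,7-trimethyldodeca-2,8,10-trienal F2. An enantioselective intramolecular Diels–Alder reaction of this smaller, more electrophilic enal under a cationic chiral oxazaborolidinium Lewis acid (diphenylprolinol-derived B-o-tolyl oxazaborolidine activated with Tf2NH, CH2Cl2, −78 → −20 °C) should give (1S,2S,4aS,8aS)-2,5,5,8a-tetramethyl-1,2,4a,5,6,7,8,8a-octahydronaphthalene-1-carbaldehyde F3. The catalyst enantiomer is to be chosen with the usual formyl C–H···O binding model and checked by correlation with 16. NaBH4 in MeOH should give [(1S,2S,4aS,8aS)-2,5,5,8a-tetramethyl-1,2,4a,5,6,7,8,8a-octahydronaphthalen-1-yl]methanol F4, and the RhCl3·3H2O alkene shift of step 8 applied to F4 should return to 16.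

Step 8 (alkene shift). Migration may stay incomplete, or the double bond may move on to the tetrasubstituted C8=C9 position, where it is conjugated with the imide. The fallback sets out from 14 and comes back at 15; it places the alkene by an oxygen relay instead of by equilibration. Hydroboration–oxidation (BH3·SMe2, THF, 0 °C; then NaBO3·4H2O) should add boron from the α face to the less hindered C7 and give the 7α-alcohol (4S)-4-benzyl-3-{[(1S,2R,3R,4aS,8aS)-3-hydroxy-2,5,5,8a-tetramethyldecahydronaphthalen-1-yl]carbonyl}-1,3-oxazolidin-2-one F5. Dess–Martin oxidation should give the 7-ketone (4S)-4-benzyl-3-{[(1S,2R,4aS,8aS)-2,5,5,8a-tetramethyl-3-oxodecahydronaphthalen-1-yl]carbonyl}-1,3-oxazolidin-2-one F6. Tf2O with 2,6-di-tert-butyl-4-methylpyridine should give the more substituted C7=C8 enol triflate (4S)-4-benzyl-3-{[(1R,4aS,8aS)-2,5,5,8a-tetramethyl-3-{[(trifluoromethyl)sulfonyl]oxy}-1,4,4a,5,6,7,8,8a-octahydronaphthalen-1-yl]carbonyl}-1,3-oxazolidin-2-one F7 (same spatial arrangement as 15; the C1 descriptor changes by priority only). Reduction with Pd(OAc)2, PPh3, HCO2H and Bu3N in DMF at 60 °C should replace the triflate by hydrogen and give 15.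

Step 13 (Negishi coupling). Zinc insertion into the β-branched iodide next to the quaternary C10, or transmetalation of the resulting hindered alkylzinc, may be slow, so that protodemetalation and aryl homocoupling take over. The fallback sets out from 16 and comes back at 22; it forms the C11–aryl bond by polar addition and then removes the oxygen. Dess–Martin oxidation (NaHCO3 buffer) of 16 should give (1S,4aS,8aS)-2,5,5,8a-tetramethyl-1,4,4a,5,6,7,8,8a-octahydronaphthalene-1-carbaldehyde (drim-7-en-11-al) F8. Bromine–magnesium exchange on 20 (iPrMgCl·LiCl, THF, −20 °C, ester tolerated) and addition to F8 should give the benzylic carbinol methyl 5-{hydroxy[(1S,4aS,8aS)-2,5,5,8a-tetramethyl-1,4,4a,5,6,7,8,8a-octahydronaphthalen-1-yl]methyl}-2,3,4-tris(methoxymethoxy)benzoate F9 as C11 epimers, which is of no consequence. NaH, CS2 and MeI should give the S-methyl xanthate methyl 2,3,4-tris(methoxymethoxy)-5-{[(methylsulfanyl)carbonothioyl]oxy[(1S,4aS,8aS)-2,5,5,8a-tetramethyl-1,4,4a,5,6,7,8,8a-octahydronaphthalen-1-yl]methyl}benzoate F10. Barton–McCombie deoxygenation (Bu3SnH, AIBN, toluene, 90 °C) should give 22.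

**Further compounds**

F1 | step 7 | (2E,8E,10E)-3,7,7-trimethyldodeca-2,8,10-trien-1-ol | OC/C=C(\C)CCCC(C)(C)/C=C/C=C/C
F2 | step 7 | (2E,8E,10E)-3,7,7-trimethyldodeca-2,8,10-trienal | O=C/C=C(\C)CCCC(C)(C)/C=C/C=C/C
F3 | step 7 | (1S,2S,4aS,8aS)-2,5,5,8a-tetramethyl-1,2,4a,5,6,7,8,8a-octahydronaphthalene-1-carbaldehyde | O=C[C@H]1[C@@H](C)C=C[C@H]2C(C)(C)CCC[C@]12C
F4 | step 7 | [(1S,2S,4aS,8aS)-2,5,5,8a-tetramethyl-1,2,4a,5,6,7,8,8a-octahydronaphthalen-1-yl]methanol | OC[C@H]1[C@@H](C)C=C[C@H]2C(C)(C)CCC[C@]12C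
F5 | step 8 | (4S)-4-benzyl-3-{[(1S,2R,3R,4aS,8aS)-3-hydroxy-2,5,5,8a-tetramethyldecahydronaphthalen-1-yl]carbonyl}-1,3-oxazolidin-2-one | O=C([C@H]1[C@@H](C)[C@H](O)C[C@H]2C(C)(C)CCC[C@]12C)N1C(=O)OC[C@@H]1Cc1ccccc1
F6 | step 8 | (4S)-4-benzyl-3-{[(1S,2R,4aS,8aS)-2,5,5,8a-tetramethyl-3-oxodecahydronaphthalen-1-yl]carbonyl}-1,3-oxazolidin-2-one | O=C([C@H]1[C@@H](C)C(=O)C[C@H]2C(C)(C)CCC[C@]12C)N1C(=O)OC[C@@H]1Cc1ccccc1
F7 | step 8 | (4S)-4-benzyl-3-{[(1R,4aS,8aS)-2,5,5,8a-tetramethyl-3-{[(trifluoromethyl)sulfonyl]oxy}-1,4,4a,5,6,7,8,8a-octahydronaphthalen-1-yl]carbonyl}-1,3-oxazolidin-2-one | O=C([C@H]1C(C)=C(OS(=O)(=O)C(F)(F)F)C[C@H]2C(C)(C)CCC[C@]12C)N1C(=O)OC[C@@H]1Cc1ccccc1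
F8 | step 13 | (1S,4aS,8aS)-2,5,5,8a-tetramethyl-1,4,4a,5,6,7,8,8a-octahydronaphthalene-1-carbaldehyde (drim-7-en-11-al) | O=C[C@H]1C(C)=CC[C@H]2C(C)(C)CCC[C@]12C
F9 | step 13 | methyl 5-{hydroxy[(1S,4aS,8aS)-2,5,5,8a-tetramethyl-1,4,4a,5,6,7,8,8a-octahydronaphthalen-1-yl]methyl}-2,3,4-tris(methoxymethoxy)benzoate | COC(=O)c1cc(C(O)[C@H]2C(C)=CC[C@H]3C(C)(C)CCC[C@]23C)c(OCOC)c(OCOC)c1OCOC
F10 | step 13 | methyl 2,3,4-tris(methoxymethoxy)-5-{[(methylsulfanyl)carbonothioyl]oxy[(1S,4aS,8aS)-2,5,5,8a-tetramethyl-1,4,4a,5,6,7,8,8a-octahydronaphthalen-1-yl]methyl}benzoate | COC(=O)c1cc(C(OC(=S)SC)[C@H]2C(C)=CC[C@H]3C(C)(C)CCC[C@]23C)c(OCOC)c(OCOC)c1OCOC
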